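**Assumption:** the target (6,8-diprenyldaidzein) has no stereocentres or stereogenic double bonds, so no stereocontrol is needed; daidzein is taken as a commercial starting material.

**Retrosynthetic overview**
1. No ring is formed: both rings of the isoflavone core are bought intact as daidzein (5).
2. C6–prenyl bond: aromatic Claisen shift of the 7-O-(1,1-dimethylallyl) ether 9, which has only C6 free ortho to oxygen.
3. C8–prenyl bond: the same Claisen shift one round earlier (6 → 8).
4. Both tertiary allyl ethers: Pd(0)-catalysed O-allylation of the more acidic 7-OH with carbonate 4, made from 1 and 2.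

**Route**

Step 1
Reactants: 1 2-methylbut-3-en-2-ol; 2 di-tert-butyl dicarbonate
Product: 4 tert-butyl (2-methylbut-3-en-2-yl) carbonate, via lithium 2-methylbut-3-en-2-olate 3 (not isolated)
Conditions: n-BuLi (1.05 equiv), THF, −78 → 0 °C; then Boc2O, 0 °C → rt; H2O quench
Reagents that add atoms: di-tert-butyl dicarbonate 2, CC(C)(C)OC(=O)OC(=O)OC(C)(C)C; n-butyllithium, [Li]CCCC (supplies the Li of 3 only)
Why: Acylation of a pre-formed tertiary lithium alkoxide by Boc2O (alkoxycarbonylation) gives the mixed carbonate cleanly, with loss of tert-butoxide and CO2.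

Step 2
Reactants: 5 daidzein (7,4'-dihydroxyisoflavone); 4 tert-butyl (2-methylbut-3-en-2-yl) carbonate
Product: 6 4'-hydroxy-7-[(2-methylbut-3-en-2-yl)oxy]isoflavone
Conditions: 4 (1.1 equiv), Pd(PPh3)4 (5 mol %), THF/DMF 4:1, 0 °C → rt, stop at full conversion of 4
Reagents that add atoms: tert-butyl (2-methylbut-3-en-2-yl) carbonate 4, C=CC(C)(C)OC(=O)OC(C)(C)C
Why: In this decarboxylative Tsuji–Trost O-allylation the released tert-butoxide ionises the vinylogous-acid 7-OH (pKa about 7) far more than the 4'-OH (pKa about 10), and the phenoxide attacks the 1,1-dimethyl-π-allyl-Pd at its substituted terminus to give the kinetic tertiary ether.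

Step 3
Reactants: 6 4'-hydroxy-7-[(2-methylbut-3-en-2-yl)oxy]isoflavone
Product: 8 daidzein carrying a prenyl group at C8 (7,4'-dihydroxy-8-(3-methylbut-2-en-1-yl)isoflavone), via C8 ortho-dienone 7 (not isolated)
Conditions: PhNEt2, 130 °C, Ar, 2–3 h
Reagents that add atoms: none
Why: Aromatic ortho-Claisen [3,3] rearrangement of the tertiary allyl aryl ether delivers a normal prenyl group, preferentially to the angular C8 of a 7-oxygenated chromone, and the dienone re-aromatises by tautomerisation; whichever ortho carbon is taken first, step 5 fills the other, so the regiochemistry here does not change the final product.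

Step 4
Reactants: 8 7,4'-dihydroxy-8-(3-methylbut-2-en-1-yl)isoflavone; 4 tert-butyl (2-methylbut-3-en-2-yl) carbonate
Product: 9 4'-hydroxy-7-[(2-methylbut-3-en-2-yl)oxy]-8-(3-methylbut-2-en-1-yl)isoflavone
Conditions: 4 (1.2 equiv), Pd(PPh3)4 (10 mol %), THF, 0 °C → rt
Reagents that add atoms: tert-butyl (2-methylbut-3-en-2-yl) carbonate 4, C=CC(C)(C)OC(=O)OC(C)(C)C
Why: The same Tsuji–Trost O-allylation, again selective for the more acidic 7-OH; the prenyl alkene has no leaving group and is inert to Pd(0).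

Step 5
Reactants: 9 4'-hydroxy-7-[(2-methylbut-3-en-2-yl)oxy]-8-(3-methylbut-2-en-1-yl)isoflavone
Product: 11 6,8-diprenyldaidzein (7,4'-dihydroxy-6,8-bis(3-methylbut-2-en-1-yl)isoflavone), via C6 ortho-dienone 10 (not isolated)
Conditions: PhNEt2, 125–130 °C, Ar, 2–3 h
Reagents that add atoms: none
Why: A second aromatic ortho-Claisen [3,3] rearrangement can end only at C6 (C8 is substituted and the para position is the ring-fusion carbon), and the amine solvent suppresses acid-promoted chroman formation from the ortho-prenylphenol.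

**Compound list**
1 | 2-methylbut-3-en-2-ol | C=CC(C)(C)O | starting material
2 | di-tert-butyl dicarbonate | CC(C)(C)OC(=O)OC(=O)OC(C)(C)C | starting material
3 | lithium 2-methylbut-3-en-2-olate | [Li+].[O-]C(C)(C)C=C | intermediate
4 | tert-butyl (2-methylbut-3-en-2-yl) carbonate | C=CC(C)(C)OC(=O)OC(C)(C)C | intermediate
5 | daidzein (7,4'-dihydroxyisoflavone) | O=c1c(-c2ccc(O)cc2)coc2cc(O)ccc12 | starting material
6 | 4'-hydroxy-7-[(2-methylbut-3-en-2-yl)oxy]isoflavone | C=CC(C)(C)Oc1ccc2c(=O)c(-c3ccc(O)cc3)coc2c1 | intermediate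
7 | 3-(4-hydroxyphenyl)-8-(3-methylbut-2-en-1-yl)-8H-chromene-4,7-dione (racemic, transient) | CC(C)=CCC1C(=O)C=CC2=C1OC=C(c1ccc(O)cc1)C2=O | intermediate
8 | 7,4'-dihydroxy-8-(3-methylbut-2-en-1-yl)isoflavone (8-prenyldaidzein) | CC(C)=CCc1c(O)ccc2c(=O)c(-c3ccc(O)cc3)coc12 | intermediate
9 | 4'-hydroxy-7-[(2-methylbut-3-en-2-yl)oxy]-8-(3-methylbut-2-en-1-yl)isoflavone | C=CC(C)(C)Oc1ccc2c(=O)c(-c3ccc(O)cc3)coc2c1CC=C(C)C | intermediate
10 | 3-(4-hydroxyphenyl)-6,8-bis(3-methylbut-2-en-1-yl)-6H-chromene-4,7-dione (racemic, transient) | CC(C)=CCC1C=C2C(=O)C(c3ccc(O)cc3)=COC2=C(CC=C(C)C)C1=O | intermediate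
11 | 6,8-diprenyldaidzein (7,4'-dihydroxy-6,8-bis(3-methylbut-2-en-1-yl)isoflavone) | CC(C)=CCc1cc2c(=O)c(-c3ccc(O)cc3)coc2c(CC=C(C)C)c1O | target

**Step count**
Total steps: 5. Longest linear sequence: 5 (1 → 4 → 6 → 8 → 9 → 11); 4 steps from daidzein 5.

**Three steps most likely to fail**

Step 2 (7-O versus 4'-O selectivity, and tertiary versus linear ether). The fallback sets out from 5 and comes back at 6. Alkylate the 7-OH of 5 with 3-chloro-3-methylbut-1-yne (K2CO3 1.1 equiv, KI, CuI cat., acetone/DMF, 50 °C) to give 4'-hydroxy-7-[(2-methylbut-3-yn-2-yl)oxy]isoflavone F1. Then semi-hydrogenate the alkyne (H2 1 atm, Lindlar Pd/CaCO3–Pb, quinoline, EtOAc, rt) to reach 6. This replaces the π-allyl chemistry by a propargylic substitution that can only give the tertiary ether.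

Step 4 (the 7-OH is now hindered by the 8-prenyl group, so the free 4'-OH competes more). The fallback sets out from 8 and comes back at 9, using a protecting group instead of relying on acidity. Silylate both phenols (TBSCl 2.5 equiv, imidazole, DMF, rt) to 7,4'-bis(tert-butyldimethylsilyloxy)-8-prenylisoflavone F2. Cleave only the much more labile 7-O-silyl ether of the vinylogous acid (K2CO3 cat., MeOH/THF, 0 °C) to 4'-(tert-butyldimethylsilyloxy)-7-hydroxy-8-prenylisoflavone F3. O-allylate with 4 and Pd(PPh3)4 as in step 4 to 4'-(tert-butyldimethylsilyloxy)-7-[(2-methylbut-3-en-2-yl)oxy]-8-prenylisoflavone F4. Remove the silyl group (TBAF/AcOH 1:1, THF, 0 °C) to give 9.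

Step 5 (the crowded tertiary ether may lose isoprene, or the product may cyclise to a chroman on heating). The fallback sets out from 8 and comes back at 11. O-prenylate the 7-OH (prenyl bromide 1.1 equiv, K2CO3, acetone, rt) to 4'-hydroxy-7-[(3-methylbut-2-en-1-yl)oxy]-8-prenylisoflavone F5. Then induce an acid-clay [1,3]-shift of the O-prenyl group to the only free ortho carbon C6 (montmorillonite K10, CH2Cl2, 0 °C → rt) to give 11 directly. Yields for this shift are typically modest.

**Further compounds**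
F1 | step 2 | 4'-hydroxy-7-[(2-methylbut-3-yn-2-yl)oxy]isoflavone | C#CC(C)(C)Oc1ccc2c(=O)c(-c3ccc(O)cc3)coc2c1
F2 | step 4 | 7,4'-bis(tert-butyldimethylsilyloxy)-8-(3-methylbut-2-en-1-yl)isoflavone | CC(C)=CCc1c(O[Si](C)(C)C(C)(C)C)ccc2c(=O)c(-c3ccc(O[Si](C)(C)C(C)(C)C)cc3)coc12
F3 | step 4 | 4'-(tert-butyldimethylsilyloxy)-7-hydroxy-8-(3-methylbut-2-en-1-yl)isoflavone | CC(C)=CCc1c(O)ccc2c(=O)c(-c3ccc(O[Si](C)(C)C(C)(C)C)cc3)coc12
F4 | step 4 | 4'-(tert-butyldimethylsilyloxy)-7-[(2-methylbut-3-en-2-yl)oxy]-8-(3-methylbut-2-en-1-yl)isoflavone | C=CC(C)(C)Oc1ccc2c(=O)c(-c3ccc(O[Si](C)(C)C(C)(C)C)cc3)coc2c1CC=C(C)C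
F5 | step 5 | 4'-hydroxy-7-[(3-methylbut-2-en-1-yl)oxy]-8-(3-methylbut-2-en-1-yl)isoflavone | CC(C)=CCOc1ccc2c(=O)c(-c3ccc(O)cc3)coc2c1CC=C(C)C
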